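## Retrosynthetic overview

1. Caespitane is (−)-α-bisabolol with Br/Cl added across its ring alkene and Br/O across its side-chain alkene. The C3(Me)Cl–C2HBr pair of ring A (cyclohexane) is a latent C2=C3 alkene, and the bromo-oxane (ring B) is the C7 tertiary alcohol added to the C10=C11 alkene.
2. Enabling feature: ring A then reads C1H2–C2H=C3(Me)–C4H2–C5H2–C6H, with C6 bonded to the carbinol carbon C7. That is an allylic terminus (C1) five atoms from a 6,7-alkene plus water, i.e. folded farnesyl diphosphate, so a terpene cyclase can make the C1–C6 bond.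
3. Ring order: ring A (enzymatic 1,6-cyclisation, sets C6 and C7), then ring B (6-endo bromoetherification, sets C10), then the ring A halogens.
4. Direct BrCl addition to a cyclohexene gives trans-diaxial adducts, but the target pair is trans-diequatorial. It is therefore built by stereoconvergent trans-diaxial dihydroxylation, double inversion through an acetoxonium ion (Br at C2), and retentive chlorination at C3.

Key step: step 2

Remark: atoms are numbered as in the farnesane skeleton; "syn" and "anti" refer to the face of ring A relative to the C6 side chain; the cyclase is assumed to be available as recombinant protein and is treated as a catalyst.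

## Route

Step 1
Reactants: 1 (2E,6E)-farnesyl bromide
Product: 2 (2E,6E)-farnesyl diphosphate triammonium salt
Conditions: (n-Bu4N)3HP2O7 (2 equiv), MeCN, rt; then Dowex 50W-X8 (NH4+ form), 25 mM NH4HCO3 in 2% i-PrOH/H2O; lyophilisation
Reagents that add atoms: tris(tetra-n-butylammonium) hydrogen diphosphate, CCCC[N+](CCCC)(CCCC)CCCC.CCCC[N+](CCCC)(CCCC)CCCC.CCCC[N+](CCCC)(CCCC)CCCC.OP(=O)([O-])OP(=O)([O-])[O-]; ammonium hydrogencarbonate, [NH4+].OC([O-])=O
Why: SN2 displacement of the primary allylic bromide by the diphosphate trianion in acetonitrile, followed by cation exchange, should give the ammonium salt with both E double bonds untouched; no stereocenter is formed.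

Step 2
Reactants: 2 (2E,6E)-farnesyl diphosphate triammonium salt
Product: 3 (−)-α-bisabolol, (2S)-6-methyl-2-[(1S)-4-methylcyclohex-3-en-1-yl]hept-5-en-2-ol
Conditions: recombinant (−)-α-bisabolol synthase (class 1 sesquiterpene cyclase, e.g. the Matricaria recutita enzyme expressed in E. coli), MgCl2 (10 mM), HEPES buffer pH 7.2, dithiothreitol, 30 °C, pentane overlay, 2 added in portions
Reagents that add atoms: water, O
Why: The enzyme binds the diphosphate through its aspartate-rich motifs and three magnesium ions, ionises the C1–O bond, returns diphosphate to C3 to give enzyme-bound nerolidyl diphosphate (so that the 2,3-bond can rotate into the cisoid geometry) and ionises again; C1 of the cisoid allyl cation is then attacked by C6 of the 6,7-double bond, and the resulting C7 bisabolyl cation is quenched by an active-site water molecule. The closest known reaction is this native conversion by α-bisabolol synthases (class 1 terpene cyclases); the nearest small-reagent counterpart, acid-promoted cyclisation of nerolidol or farnesol, gives racemic mixtures of bisabolols and bisabolenes. Ring A closes by a 1,6-closure of the farnesyl chain, 6-exo-trig with respect to the attacking 6,7-alkene, with the former 2,3-double bond ending up endocyclic. C6 (S) is controlled by the enzyme-imposed chain fold, which presents one face of the 6,7-alkene to C1, and C7 (S) by the fixed position of the water molecule that captures one face of the planar cation. The step needs 1,6-closure rather than 1,10- or 1,11-closure, hydration rather than proton loss to bisabolenes, and no premature hydrolysis to farnesol or nerolidol; the active-site contour secures these, helped by the head-to-tail methyl pattern of the substrate, which makes C7 the only tertiary cation reachable through a six-membered transition state.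

Step 3
Reactants: 3 (−)-α-bisabolol
Product: 4 (3R,6S)-3-bromo-2,2,6-trimethyl-6-[(1S)-4-methylcyclohex-3-en-1-yl]oxane
Conditions: 2,4,4,6-tetrabromocyclohexa-2,5-dienone (TBCO, 1.1 equiv), MeNO2, 0 °C to rt, dark
Reagents that add atoms: 2,4,4,6-tetrabromocyclohexa-2,5-dienone, O=C1C(Br)=CC(Br)(Br)C=C1Br
Why: Bromonium-induced 6-endo-trig etherification: TBCO transfers Br+ to the isopropylidene alkene and the C7 hydroxyl opens the bromonium ion at the tertiary C11 (Markovnikov) through a chair transition state with bromine equatorial (anti addition) and ring A equatorial at C7 (C7 methyl axial), which should set C10 as R with Br trans to ring A; capture of the ring A alkene by the same hydroxyl needs a boat-shaped bicyclic transition state and should be slower.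

Step 4
Reactants: 4 (3R,6S)-3-bromo-2,2,6-trimethyl-6-[(1S)-4-methylcyclohex-3-en-1-yl]oxane
Product: 7 (1R,2R,4S)-4-[(2S,5R)-5-bromo-2,6,6-trimethyloxan-2-yl]-1-methylcyclohexane-1,2-diol, via syn-epoxide 5 (not isolated), via anti-epoxide 6 (not isolated)
Conditions: m-CPBA (1.2 equiv), NaHCO3, CH2Cl2, 0 °C; then crude epoxides, HClO4 (5 mol %), THF/H2O 3:1, rt
Reagents that add atoms: 3-chloroperoxybenzoic acid, OOC(=O)c1cccc(Cl)c1; water, O
Why: Prilezhaev epoxidation is not face-selective, but acid-catalysed hydrolysis is stereoconvergent by the Fürst–Plattner rule (trans-diaxial opening): water attacks the syn-epoxide at the secondary C2 and the anti-epoxide at the tertiary C3, so both should give the same diol with C2–OH axial and anti and C3–OH axial and syn (both R), as is known for mixtures of cis- and trans-limonene oxide.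

Step 5
Reactants: 7 (1R,2R,4S)-4-[(2S,5R)-5-bromo-2,6,6-trimethyloxan-2-yl]-1-methylcyclohexane-1,2-diol
Product: 8 (1R,2R,5S)-5-[(2S,5R)-5-bromo-2,6,6-trimethyloxan-2-yl]-2-hydroxy-2-methylcyclohexyl acetate
Conditions: Ac2O (1.2 equiv), pyridine, DMAP (5 mol %), CH2Cl2, 0 °C to rt
Reagents that add atoms: acetic anhydride, CC(=O)OC(C)=O
Why: Steric chemoselectivity of DMAP-catalysed acylation: the secondary C2 hydroxyl should be acetylated and the tertiary C3 hydroxyl left free; no stereocenter changes.

Step 6
Reactants: 8 (1R,2R,5S)-5-[(2S,5R)-5-bromo-2,6,6-trimethyloxan-2-yl]-2-hydroxy-2-methylcyclohexyl acetate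
Product: 11 (1S,2S,4S)-2-bromo-4-[(2S,5R)-5-bromo-2,6,6-trimethyloxan-2-yl]-1-methylcyclohexyl acetate, via bromosulfite 9 (not isolated), via acetoxonium bromide 10 (not isolated)
Conditions: SOBr2 (1.2 equiv), 2,6-lutidine (1.3 equiv), CH2Cl2, −40 °C to rt
Reagents that add atoms: thionyl bromide, O=S(Br)Br
Why: Neighbouring-group (acetoxonium) participation, the reaction type behind the HBr/AcOH conversion of diols into bromo acetates: the tertiary bromosulfite ionises with rear-side attack of the antiperiplanar axial acetate (inversion at C3) to the cis-fused dioxolanylium ion 10, which bromide should open by SN2 at the secondary C2, whose C–O bond is axial (inversion at C2), giving the trans-diequatorial bromo acetate with Br syn; collapse at the tertiary C3 only gives a diaxial tertiary bromide that re-ionises to 10, whereas 11 cannot re-ionise because its Br and OAc are gauche.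

Step 7
Reactants: 11 (1S,2S,4S)-2-bromo-4-[(2S,5R)-5-bromo-2,6,6-trimethyloxan-2-yl]-1-methylcyclohexyl acetate
Product: 12 (1S,2S,4S)-2-bromo-4-[(2S,5R)-5-bromo-2,6,6-trimethyloxan-2-yl]-1-methylcyclohexan-1-ol
Conditions: i-Bu2AlH (2.5 equiv), CH2Cl2, −78 °C; aqueous KNaC4H4O6 work-up
Reagents that add atoms: none
Why: Reductive cleavage of the ester at the acyl carbon by i-Bu2AlH at low temperature frees the hindered tertiary hydroxyl without base, so neither epoxide closure nor elimination is expected and the C–Br bonds and all stereocenters stay untouched.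

Step 8
Reactants: 12 (1S,2S,4S)-2-bromo-4-[(2S,5R)-5-bromo-2,6,6-trimethyloxan-2-yl]-1-methylcyclohexan-1-ol
Product: 14 caespitane, (3R,6S)-3-bromo-6-[(1S,3S,4S)-3-bromo-4-chloro-4-methylcyclohexyl]-2,2,6-trimethyloxane, via chlorosulfite 13 (not isolated)
Conditions: SOCl2 (3 equiv), Et2O, −20 °C to rt, no amine base
Reagents that add atoms: thionyl chloride, O=S(Cl)Cl
Why: Deoxychlorination of a tertiary alcohol by thionyl chloride without base (SNi, ion-pair return): chlorosulfite 13 ionises to a tertiary cation shielded on its syn face by the neighbouring C2 bromine (bromonium-type bridging) and collapses with the chloride released on the face the oxygen left, so C3 should be chlorinated with retention (Cl equatorial, methyl axial), completing the trans-diequatorial Br/Cl pair.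

## Compound list

1 | (2E,6E)-farnesyl bromide | CC(C)=CCC/C(C)=C/CC/C(C)=C/CBr | starting material
2 | (2E,6E)-farnesyl diphosphate triammonium salt | CC(C)=CCC/C(C)=C/CC/C(C)=C/COP(=O)([O-])OP(=O)([O-])[O-].[NH4+].[NH4+].[NH4+] | intermediate
3 | (−)-α-bisabolol, (2S)-6-methyl-2-[(1S)-4-methylcyclohex-3-en-1-yl]hept-5-en-2-ol | CC(C)=CCC[C@](C)(O)[C@H]1CCC(C)=CC1 | intermediate
4 | (3R,6S)-3-bromo-2,2,6-trimethyl-6-[(1S)-4-methylcyclohex-3-en-1-yl]oxane | CC1(C)O[C@](C)([C@H]2CCC(C)=CC2)CC[C@H]1Br | intermediate
5 | syn-epoxide of 4 (oxirane oxygen cis to the oxanyl group, methyl trans) | CC1(C)O[C@](C)([C@H]2CC[C@@]3(C)O[C@H]3C2)CC[C@H]1Br | intermediate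
6 | anti-epoxide of 4 (oxirane oxygen trans to the oxanyl group, methyl cis) | CC1(C)O[C@](C)([C@H]2CC[C@]3(C)O[C@@H]3C2)CC[C@H]1Br | intermediate
7 | (1R,2R,4S)-4-[(2S,5R)-5-bromo-2,6,6-trimethyloxan-2-yl]-1-methylcyclohexane-1,2-diol (trans-diaxial diol) | CC1(C)O[C@](C)([C@H]2CC[C@@](C)(O)[C@H](O)C2)CC[C@H]1Br | intermediate
8 | (1R,2R,5S)-5-[(2S,5R)-5-bromo-2,6,6-trimethyloxan-2-yl]-2-hydroxy-2-methylcyclohexyl acetate | CC1(C)O[C@](C)([C@H]2CC[C@@](C)(O)[C@H](OC(C)=O)C2)CC[C@H]1Br | intermediate
9 | tertiary bromosulfite ester of 8 | CC1(C)O[C@](C)([C@H]2CC[C@@](C)(OS(Br)=O)[C@H](OC(C)=O)C2)CC[C@H]1Br | intermediate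
10 | cis-fused 2-methyl-1,3-dioxolan-2-ylium bromide (acetoxonium ion, both oxygens anti) | CC1(C)O[C@](C)([C@H]2CC[C@]3(C)OC(C)=[O+][C@@H]3C2)CC[C@H]1Br.[Br-] | intermediate
11 | (1S,2S,4S)-2-bromo-4-[(2S,5R)-5-bromo-2,6,6-trimethyloxan-2-yl]-1-methylcyclohexyl acetate | CC1(C)O[C@](C)([C@H]2CC[C@](C)(OC(C)=O)[C@@H](Br)C2)CC[C@H]1Br | intermediate
12 | (1S,2S,4S)-2-bromo-4-[(2S,5R)-5-bromo-2,6,6-trimethyloxan-2-yl]-1-methylcyclohexan-1-ol | CC1(C)O[C@](C)([C@H]2CC[C@](C)(O)[C@@H](Br)C2)CC[C@H]1Br | intermediate
13 | tertiary chlorosulfite ester of 12 | CC1(C)O[C@](C)([C@H]2CC[C@](C)(OS(Cl)=O)[C@@H](Br)C2)CC[C@H]1Br | intermediate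
14 | caespitane, (3R,6S)-3-bromo-6-[(1S,3S,4S)-3-bromo-4-chloro-4-methylcyclohexyl]-2,2,6-trimethyloxane | CC1(C)O[C@](C)([C@H]2CC[C@](C)(Cl)[C@@H](Br)C2)CC[C@H]1Br | target

## Step count and risks

Total step count: 8. Longest linear sequence: 8 steps (fully linear from 1).

Steps most likely to fail:

**Step 6.** Bromide may collapse at the tertiary carbon of the acetoxonium ion, the ion may lose a proton (E1), or the acidic medium may open ring B. The fallback sets out from 8 and returns at 12. The same ion is generated with CF3SO3H (10 mol %) in MeCN/H2O at 0 °C and captured by water at the dioxolanylium carbon, which should give the cis-hydroxy acetate (1R,2S,5S)-5-[(2S,5R)-5-bromo-2,6,6-trimethyloxan-2-yl]-2-hydroxy-2-methylcyclohexyl acetate F1. Methanolysis (K2CO3, MeOH) gives the cis-diol (1S,2R,4S)-4-[(2S,5R)-5-bromo-2,6,6-trimethyloxan-2-yl]-1-methylcyclohexane-1,2-diol F2. 1,1'-Sulfonyldiimidazole and NaH in THF convert it into the cyclic sulfate F3. LiBr in THF opens this irreversibly at the secondary carbon with inversion to the lithium bromo sulfate F4, and H2SO4 (cat.) with one equivalent of water in THF hydrolyses the sulfate ester to 12.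

**Step 8.** The ion pair may lose a proton (E1), lose its stereochemical memory at C3, or let bromine migrate. The fallback sets out from 12 and returns at 14. SOCl2 in pyridine at 0 °C dehydrates the equatorial tertiary alcohol towards the methyl group, because no ring hydrogen is antiperiplanar to the equatorial C–O bond, which should give the exocyclic alkene (3R,6S)-3-bromo-6-[(1S,3S)-3-bromo-4-methylidenecyclohexyl]-2,2,6-trimethyloxane F5. Anhydrous HCl in CH2Cl2 at −78 °C then adds in the Markovnikov sense, with the neighbouring bromine bridging the tertiary cation so that chloride enters anti to it, giving 14.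

**Step 3.** The hydroxyl may close 5-exo to a tetrahydrofuran, it may capture the ring A bromonium ion instead, or facial control at C10 may be poor. The fallback sets out from 3 and returns at 4. Reversible oxymercuration with Hg(OCOCF3)2 in MeNO2 at 0 °C, followed by aqueous KBr, puts the cyclisation under thermodynamic control and should give the six-membered organomercurial with equatorial mercury, bromo[(3R,6S)-2,2,6-trimethyl-6-[(1S)-4-methylcyclohex-3-en-1-yl]oxan-3-yl]mercury F6. Bromodemercuration with Br2 (1.0 equiv) and LiBr in pyridine at −20 °C in the dark (polar, retentive cleavage of the C–Hg bond) gives 4.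

## Further compounds

F1 | step 6 | (1R,2S,5S)-5-[(2S,5R)-5-bromo-2,6,6-trimethyloxan-2-yl]-2-hydroxy-2-methylcyclohexyl acetate | CC1(C)O[C@](C)([C@H]2CC[C@](C)(O)[C@H](OC(C)=O)C2)CC[C@H]1Br
F2 | step 6 | (1S,2R,4S)-4-[(2S,5R)-5-bromo-2,6,6-trimethyloxan-2-yl]-1-methylcyclohexane-1,2-diol | CC1(C)O[C@](C)([C@H]2CC[C@](C)(O)[C@H](O)C2)CC[C@H]1Br
F3 | step 6 | cyclic sulfate of F2 | CC1(C)O[C@](C)([C@H]2CC[C@]3(C)OS(=O)(=O)O[C@@H]3C2)CC[C@H]1Br
F4 | step 6 | lithium (1S,2S,4S)-2-bromo-4-[(2S,5R)-5-bromo-2,6,6-trimethyloxan-2-yl]-1-methylcyclohexyl sulfate | CC1(C)O[C@](C)([C@H]2CC[C@](C)(OS(=O)(=O)[O-])[C@@H](Br)C2)CC[C@H]1Br.[Li+]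
F5 | step 8 | (3R,6S)-3-bromo-6-[(1S,3S)-3-bromo-4-methylidenecyclohexyl]-2,2,6-trimethyloxane | CC1(C)O[C@](C)([C@H]2CCC(=C)[C@@H](Br)C2)CC[C@H]1Br
F6 | step 3 | bromo[(3R,6S)-2,2,6-trimethyl-6-[(1S)-4-methylcyclohex-3-en-1-yl]oxan-3-yl]mercury | CC1(C)O[C@](C)([C@H]2CCC(C)=CC2)CC[C@H]1[Hg]Br
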